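## Retrosynthetic overview
1. The C9=C10 enone is made last (desilylation at C11, then IBX oxidation/dehydrogenation), after both angelates are put on a C5,C15-diol with angelic anhydride.
2. The diol comes from LiAlH4 opening of a dioxanone; C7–H from Barton–McCombie removal of an aldol hydroxyl; the seven-membered ring from ring-closing metathesis (C3–C4).
3. Key disconnection C6–C7: aldol union of a Seebach dioxanone enolate (C4–C6, C14, C15) with a bicyclo[3.1.1]heptan-6-one (C1–C3, C7–C13), two halves of similar size.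
4. The bicyclic ketone comes from an intramolecular vinylketene [2+2] of a trienoic acid made by an asymmetric vinylogous Mukaiyama aldol; the dioxanone from an asymmetric thioester aldol with crotonaldehyde.
5. Ring order: cyclobutane and six-membered ring together, then the seven-membered ring, enone last.

Locants C1–C15 are those of the target's tricyclo[5.4.0.0^2,8]undecane skeleton (C12, C13, C14 = methyls on C2, C9, C6; C15 = CH2O carbon on C6).
Assumption: the enantiomer named for each chiral catalyst or ligand is the one taken to give the configuration shown; if the sense of induction is the reverse, its mirror image is used.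

## Route

Step 1
Reactants: 1 (2E)-3-methylpent-2-en-4-yn-1-ol
Product: 2 (2E)-3-methylpenta-2,4-dien-1-ol
Conditions: H2 (1 atm), Pd/CaCO3 poisoned with Pb(OAc)2, quinoline, EtOAc, 0 °C
Reagents that add atoms: none
Why: Lindlar semihydrogenation stops at the vinyl stage and leaves the E-trisubstituted alkene untouched, with no stereocentre formed.

Step 2
Reactants: 2 (2E)-3-methylpenta-2,4-dien-1-ol
Product: 3 (2E)-3-methylpenta-2,4-dienal
Conditions: MnO2, CH2Cl2, rt
Reagents that add atoms: none
Why: MnO2 oxidation of the allylic alcohol gives the dienal without E/Z isomerisation or over-oxidation.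

Step 3
Reactants: 4 3-methylbut-2-enoic acid
Product: 5 tert-butyldimethylsilyl 3-methylbut-2-enoate
Conditions: TBSCl, imidazole, CH2Cl2, rt
Reagents that add atoms: tert-butyl(chloro)dimethylsilane (CC(C)(C)[Si](C)(C)Cl)
Why: O-silylation of the carboxylic acid gives the silyl ester needed for a bis-silyl ketene acetal.

Step 4
Reactants: 5 tert-butyldimethylsilyl 3-methylbut-2-enoate
Product: 7 1,1-bis[(tert-butyldimethylsilyl)oxy]-3-methylbuta-1,3-diene, via lithium dienolate 6 (not isolated)
Conditions: LiN(iPr)2, THF, −78 °C; then TBSCl, DMPU, −78 °C → rt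
Reagents that add atoms: tert-butyl(chloro)dimethylsilane (CC(C)(C)[Si](C)(C)Cl)
Why: Kinetic γ-deprotonation of the senecioate and O-silylation give the bis-silyl dienolate used as vinylogous donor, with no stereocentre formed.

Step 5
Reactants: 3 (2E)-3-methylpenta-2,4-dienal; 7 1,1-bis[(tert-butyldimethylsilyl)oxy]-3-methylbuta-1,3-diene
Product: 9 (2E,5S,6E)-5-[(tert-butyldimethylsilyl)oxy]-3,7-dimethylnona-2,6,8-trienoic acid, via silyl ester 8 (not isolated)
Conditions: (S)-3,3′-bis[3,5-bis(trifluoromethyl)phenyl]-1,1′-binaphthalene-2,2′-disulfonimide (5 mol %), Et2O, −78 °C; then K2CO3, MeOH, 0 °C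
Reagents that add atoms: none
Why: In this catalytic asymmetric vinylogous Mukaiyama aldol the dienolate adds 1,2 to the aldehyde through its γ-carbon, the chiral disulfonimide anion selects the aldehyde face to set the 5S centre (C11), the silyl group moves to the new oxygen, and the labile silyl ester is cleaved by methanolysis.

Step 6
Reactants: 9 (2E,5S,6E)-5-[(tert-butyldimethylsilyl)oxy]-3,7-dimethylnona-2,6,8-trienoic acid
Product: 12 (1R,2S,5R,7R)-2-[(tert-butyldimethylsilyl)oxy]-7-ethenyl-7-methyl-4-methylidenebicyclo[3.1.1]heptan-6-one, via acid chloride 10 (not isolated), via vinylketene 11 (not isolated)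
Conditions: 1-chloro-N,N,2-trimethylprop-1-en-1-amine, CH2Cl2, 0 °C; then Et3N, toluene, 110 °C, high dilution
Reagents that add atoms: none
Why: In this intramolecular vinylketene–alkene [2+2] (Snider–Corey bicyclo[3.1.1]heptanone synthesis) the ketene carbonyl carbon bonds to C1 and its α-carbon to the more substituted C2, the E-alkene puts the C2 methyl syn to the three-carbon bridge, and allylic 1,3-strain keeps the C11–H toward that methyl so the silyloxy group ends on the side of the carbonyl bridge, which sets C1, C2 and C8 from the 5S centre.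

Step 7
Reactants: 13 S-ethyl propanethioate
Product: 15 (Z)-[1-(ethylsulfanyl)prop-1-enyl]oxy(trimethyl)silane, via lithium enolate 14 (not isolated)
Conditions: LiN(iPr)2, THF, −78 °C; then TMSCl
Reagents that add atoms: chlorotrimethylsilane (C[Si](C)(C)Cl)
Why: Kinetic enolisation of the thioester and O-silylation give the Z ketene silyl thioacetal required for a syn-selective Mukaiyama aldol.

Step 8
Reactants: 15 (Z)-[1-(ethylsulfanyl)prop-1-enyl]oxy(trimethyl)silane; 16 (2E)-but-2-enal
Product: 18 S-ethyl (2S,3R,4E)-3-hydroxy-2-methylhex-4-enethioate, via O-silyl aldol 17 (not isolated)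
Conditions: Sn(OTf)2 (20 mol %), (S)-1-methyl-2-[(naphthalen-1-ylamino)methyl]pyrrolidine (22 mol %), EtCN, −78 °C, slow addition; then 1 M HCl, THF
Reagents that add atoms: none
Why: The Kobayashi–Mukaiyama catalytic asymmetric aldol (chiral diamine–Sn(OTf)2) adds the thioacetal to the aldehyde face chosen by the ligand and gives the syn adduct, setting 3R (the future C5) and a 2S centre that is erased later.

Step 9
Reactants: 18 S-ethyl (2S,3R,4E)-3-hydroxy-2-methylhex-4-enethioate
Product: 19 (2S,3R,4E)-3-hydroxy-2-methylhex-4-enoic acid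
Conditions: LiOH, THF/H2O, 0 °C; then 1 M HCl
Reagents that add atoms: lithium hydroxide ([Li+].[OH-])
Why: Mild saponification of the activated thioester frees the β-hydroxy acid without touching the carbinol centre.

Step 10
Reactants: 19 (2S,3R,4E)-3-hydroxy-2-methylhex-4-enoic acid
Product: 20 (2R,5S,6R)-2-tert-butyl-5-methyl-6-[(1E)-prop-1-enyl]-1,3-dioxan-4-one
Conditions: t-BuCHO, camphorsulfonic acid (5 mol %), CH2Cl2, 4 Å molecular sieves, 0 °C → rt
Reagents that add atoms: 2,2-dimethylpropanal (CC(C)(C)C=O)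
Why: Acetalisation to a Seebach 1,3-dioxan-4-one protects the C5 oxygen and the acid together, the acetal centre forming under thermodynamic control cis to the propenyl group (both equatorial).

Step 11
Reactants: 20 (2R,5S,6R)-2-tert-butyl-5-methyl-6-[(1E)-prop-1-enyl]-1,3-dioxan-4-one; 12 (1R,2S,5R,7R)-2-[(tert-butyldimethylsilyl)oxy]-7-ethenyl-7-methyl-4-methylidenebicyclo[3.1.1]heptan-6-one
Product: 22 dioxanone-substituted bicyclo[3.1.1]heptan-6-ol (C6–C7 bond formed), via lithium enolate 21 (not isolated)
Conditions: LiN(iPr)2, THF, −78 °C; then 12, −78 °C; AcOH, −78 °C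
Reagents that add atoms: none
Why: In this aldol addition of a dioxanone lithium enolate to a strained, non-enolisable cyclobutanone the enolate reacts anti to the propenyl group on the neighbouring ring carbon (sets C6), and the ketone is approached from the face of the C2 bridge, which carries only the flat vinyl group, because C10 of the three-carbon bridge and the C11 silyloxy group close the other face (sets C7 with the hydroxyl toward the three-carbon bridge).

Step 12
Reactants: 22 dioxanone-substituted bicyclo[3.1.1]heptan-6-ol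
Product: 24 tricyclic hydroxy dioxanone (seven-membered ring closed; C9 epimers), via cycloheptene 23 (not isolated)
Conditions: second-generation Grubbs catalyst (H2IMes)(PCy3)Cl2Ru=CHPh (5 mol %), toluene, 60 °C; then H2 (10 bar), 70 °C
Reagents that add atoms: none
Why: Ring-closing metathesis joins the vinyl group on C2 and the propenyl group on C5, which sit on the same face of the cyclobutane, and the ruthenium residue then hydrogenates the new alkene and the exocyclic methylene in tandem, the C9 centre so formed being removed again in step 19.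

Step 13
Reactants: 24 tricyclic hydroxy dioxanone (C9 epimers)
Product: 26 S-methyl xanthate of 24, via sodium xanthate 25 (not isolated)
Conditions: NaN(SiMe3)2, CS2, THF, −78 °C; then MeI, −78 → 0 °C
Reagents that add atoms: carbon disulfide (S=C=S); iodomethane (CI)
Why: Xanthate formation traps the tertiary alkoxide at once with CS2 at low temperature, which suppresses retro-aldol cleavage and silyl migration, and no stereocentre changes.

Step 14
Reactants: 26 S-methyl xanthate of 24
Product: 27 tricyclic dioxanone with C7–H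
Conditions: Bu3SnH, AIBN, toluene, 100 °C
Reagents that add atoms: none
Why: In this Barton–McCombie deoxygenation the tertiary xanthate cannot undergo Chugaev elimination (its β-hydrogens are bridgehead), and the C7 radical held in the closed ring system can take hydrogen only at the position the oxygen left, giving the required C7–H.

Step 15
Reactants: 27 tricyclic dioxanone with C7–H
Product: 28 (1R,2R,5R,6S,7S,8S,11S)-11-[(tert-butyldimethylsilyl)oxy]-6-(hydroxymethyl)-2,6,9-trimethyltricyclo[5.4.0.0^2,8]undecan-5-ol (C9 epimers)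
Conditions: LiAlH4, THF, 0 °C → rt
Reagents that add atoms: none
Why: Hydride reduction of the acylal carbonyl gives the C15 primary alcohol and releases the C5 alcohol by collapse of the hemiacetal, with the silyl ether and all stereocentres untouched.

Step 16
Reactants: 29 (2Z)-2-methylbut-2-enoic acid (angelic acid), two equivalents
Product: 30 (2Z)-2-methylbut-2-enoic anhydride (angelic anhydride)
Conditions: DCC (0.5 equiv per acid), CH2Cl2, 0 °C → rt
Reagents that add atoms: (2Z)-2-methylbut-2-enoic acid, the second equivalent of 29 (C/C=C(/C)C(=O)O)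
Why: Carbodiimide dehydration condenses two molecules of the acid to the symmetrical anhydride under neutral conditions that do not isomerise the Z double bond.

Step 17
Reactants: 28 silyl-protected diol (C9 epimers); 30 (2Z)-2-methylbut-2-enoic anhydride, two equivalents consumed
Product: 32 5,15-bis-angelate of 28, via dilithium dialkoxide 31 (not isolated)
Conditions: LiN(SiMe3)2 (2.2 equiv), THF, −78 °C; then 30 (3 equiv), −78 → 0 °C
Reagents that add atoms: (2Z)-2-methylbut-2-enoic anhydride, the second equivalent of 30 (C/C=C(/C)C(=O)OC(=O)/C(C)=C\C)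
Why: Acylating the preformed lithium alkoxides with one molecule of anhydride each esterifies both hindered hydroxyls without the nucleophilic catalysts that isomerise angelates to tiglates.

Step 18
Reactants: 32 5,15-bis-angelate of 28
Product: 33 11-hydroxy bis-angelate (C9 epimers)
Conditions: HF·pyridine, THF, 0 °C → rt
Reagents that add atoms: none
Why: Fluoride-mediated desilylation under buffered acidic conditions frees the C11 alcohol and leaves the angelate esters intact.

Step 19
Reactants: 33 11-hydroxy bis-angelate (C9 epimers)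
Product: 35 [(1R,2R,5R,6S,7S,8R)-2,6,9-trimethyl-5-{[(2Z)-2-methylbut-2-enoyl]oxy}-11-oxotricyclo[5.4.0.0^2,8]undec-9-en-6-yl]methyl (2Z)-2-methylbut-2-enoate, via saturated ketone 34 (not isolated)
Conditions: IBX (4 equiv), DMSO, 75 °C
Reagents that add atoms: none
Why: IBX oxidises the alcohol to the ketone and then dehydrogenates it (Nicolaou dehydrogenation) only toward C10–C9, because C1 is a bridgehead and C2 has no hydrogen, which gives the enone and removes the C9 centre.

## Compound list
1 | (2E)-3-methylpent-2-en-4-yn-1-ol | C#C/C(C)=C/CO | starting material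
2 | (2E)-3-methylpenta-2,4-dien-1-ol | C=C/C(C)=C/CO | intermediate
3 | (2E)-3-methylpenta-2,4-dienal | C=C/C(C)=C/C=O | intermediate
4 | 3-methylbut-2-enoic acid | CC(C)=CC(=O)O | starting material
5 | tert-butyldimethylsilyl 3-methylbut-2-enoate | CC(C)=CC(=O)O[Si](C)(C)C(C)(C)C | intermediate
6 | lithium 1-[(tert-butyldimethylsilyl)oxy]-3-methylbuta-1,3-dien-1-olate | [Li+].[O-]C(O[Si](C)(C)C(C)(C)C)=CC(C)=C | intermediate
7 | 1,1-bis[(tert-butyldimethylsilyl)oxy]-3-methylbuta-1,3-diene | C=C(C)C=C(O[Si](C)(C)C(C)(C)C)O[Si](C)(C)C(C)(C)C | intermediate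
8 | tert-butyldimethylsilyl (2E,5S,6E)-5-[(tert-butyldimethylsilyl)oxy]-3,7-dimethylnona-2,6,8-trienoate | CC(C)(C)[Si](C)(C)OC(=O)/C=C(\C)C[C@H](O[Si](C)(C)C(C)(C)C)/C=C(\C)C=C | intermediate
9 | (2E,5S,6E)-5-[(tert-butyldimethylsilyl)oxy]-3,7-dimethylnona-2,6,8-trienoic acid | OC(=O)/C=C(\C)C[C@H](O[Si](C)(C)C(C)(C)C)/C=C(\C)C=C | intermediate
10 | acid chloride of 9 | ClC(=O)/C=C(\C)C[C@H](O[Si](C)(C)C(C)(C)C)/C=C(\C)C=C | intermediate
11 | vinylketene from 10: (5S,6E)-5-silyloxy-7-methyl-3-methylidenenona-1,6,8-trien-1-one | O=C=CC(=C)C[C@H](O[Si](C)(C)C(C)(C)C)/C=C(\C)C=C | intermediate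
12 | (1R,2S,5R,7R)-2-[(tert-butyldimethylsilyl)oxy]-7-ethenyl-7-methyl-4-methylidenebicyclo[3.1.1]heptan-6-one (methyl syn to the three-carbon bridge, silyloxy syn to the carbonyl bridge) | O=C1[C@H]2[C@@H](O[Si](C)(C)C(C)(C)C)CC(=C)[C@@H]1[C@@]2(C)C=C | intermediate
13 | S-ethyl propanethioate | CCC(=O)SCC | starting material
14 | lithium (Z)-1-(ethylsulfanyl)prop-1-en-1-olate (methyl trans to the O–Li oxygen) | [Li+].[O-]/C(SCC)=C/C | intermediate
15 | (Z)-[1-(ethylsulfanyl)prop-1-enyl]oxy(trimethyl)silane | C/C=C(/O[Si](C)(C)C)SCC | intermediate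
16 | (2E)-but-2-enal | C/C=C/C=O | starting material
17 | S-ethyl (2S,3R,4E)-2-methyl-3-[(trimethylsilyl)oxy]hex-4-enethioate | CCSC(=O)[C@@H](C)[C@H](O[Si](C)(C)C)/C=C/C | intermediate
18 | S-ethyl (2S,3R,4E)-3-hydroxy-2-methylhex-4-enethioate | CCSC(=O)[C@@H](C)[C@H](O)/C=C/C | intermediate
19 | (2S,3R,4E)-3-hydroxy-2-methylhex-4-enoic acid | OC(=O)[C@@H](C)[C@H](O)/C=C/C | intermediate
20 | (2R,5S,6R)-2-tert-butyl-5-methyl-6-[(1E)-prop-1-enyl]-1,3-dioxan-4-one | O=C1O[C@H](C(C)(C)C)O[C@H](/C=C/C)[C@@H]1C | intermediate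
21 | lithium enolate of 20 | [Li+].[O-]C1=C(C)[C@@H](/C=C/C)O[C@@H](C(C)(C)C)O1 | intermediate
22 | aldol adduct: C5 of dioxanone 20 (new bond trans to propenyl, methyl cis) joined to the former carbonyl carbon of 12, hydroxyl on the face of the three-carbon bridge | O[C@@]1([C@@]3(C)C(=O)O[C@H](C(C)(C)C)O[C@@H]3/C=C/C)[C@H]2[C@@H](O[Si](C)(C)C(C)(C)C)CC(=C)[C@@H]1[C@@]2(C)C=C | intermediate
23 | ring-closed cycloheptene (C3=C4) from 22, exocyclic methylene still present | O[C@@]1([C@@]3(C)C(=O)O[C@H](C(C)(C)C)O[C@@H]34)[C@H]2[C@@H](O[Si](C)(C)C(C)(C)C)CC(=C)[C@@H]1[C@@]2(C)C=C4 | intermediate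
24 | saturated tricyclic hydroxy dioxanone (C7–OH; C9 epimers) | O[C@@]1([C@@]3(C)C(=O)O[C@H](C(C)(C)C)O[C@@H]34)[C@H]2[C@@H](O[Si](C)(C)C(C)(C)C)CC(C)[C@@H]1[C@@]2(C)CC4 | intermediate
25 | sodium xanthate of 24 | [Na+].[S-]C(=S)O[C@@]1([C@@]3(C)C(=O)O[C@H](C(C)(C)C)O[C@@H]34)[C@H]2[C@@H](O[Si](C)(C)C(C)(C)C)CC(C)[C@@H]1[C@@]2(C)CC4 | intermediate
26 | S-methyl xanthate of 24 | CSC(=S)O[C@@]1([C@@]3(C)C(=O)O[C@H](C(C)(C)C)O[C@@H]34)[C@H]2[C@@H](O[Si](C)(C)C(C)(C)C)CC(C)[C@@H]1[C@@]2(C)CC4 | intermediate
27 | tricyclic dioxanone with C7–H (C9 epimers) | [C@@H]1([C@@]3(C)C(=O)O[C@H](C(C)(C)C)O[C@@H]34)[C@H]2[C@@H](O[Si](C)(C)C(C)(C)C)CC(C)[C@@H]1[C@@]2(C)CC4 | intermediate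
28 | (1R,2R,5R,6S,7S,8S,11S)-11-[(tert-butyldimethylsilyl)oxy]-6-(hydroxymethyl)-2,6,9-trimethyltricyclo[5.4.0.0^2,8]undecan-5-ol (C9 epimers) | OC[C@]1(C)[C@@H]2[C@H]3[C@@H](O[Si](C)(C)C(C)(C)C)CC(C)[C@@H]2[C@@]3(C)CC[C@H]1O | intermediate
29 | (2Z)-2-methylbut-2-enoic acid (angelic acid) | C/C=C(/C)C(=O)O | starting material
30 | (2Z)-2-methylbut-2-enoic anhydride | C/C=C(/C)C(=O)OC(=O)/C(C)=C\C | intermediate
31 | dilithium dialkoxide of 28 | [Li+].[Li+].[O-]C[C@]1(C)[C@@H]2[C@H]3[C@@H](O[Si](C)(C)C(C)(C)C)CC(C)[C@@H]2[C@@]3(C)CC[C@H]1[O-] | intermediate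
32 | 5,15-bis[(2Z)-2-methylbut-2-enoate] of 28 (11-silyloxy; C9 epimers) | C/C=C(/C)C(=O)OC[C@]1(C)[C@@H]2[C@H]3[C@@H](O[Si](C)(C)C(C)(C)C)CC(C)[C@@H]2[C@@]3(C)CC[C@H]1OC(=O)/C(C)=C\C | intermediate
33 | 11-hydroxy bis-angelate (C9 epimers) | C/C=C(/C)C(=O)OC[C@]1(C)[C@@H]2[C@H]3[C@@H](O)CC(C)[C@@H]2[C@@]3(C)CC[C@H]1OC(=O)/C(C)=C\C | intermediate
34 | 11-oxo bis-angelate (C9 epimers) | C/C=C(/C)C(=O)OC[C@]1(C)[C@@H]2[C@H]3C(=O)CC(C)[C@@H]2[C@@]3(C)CC[C@H]1OC(=O)/C(C)=C\C | intermediate
35 | [(1R,2R,5R,6S,7S,8R)-2,6,9-trimethyl-5-{[(2Z)-2-methylbut-2-enoyl]oxy}-11-oxotricyclo[5.4.0.0^2,8]undec-9-en-6-yl]methyl (2Z)-2-methylbut-2-enoate | C/C=C(/C)C(=O)OC[C@]1(C)[C@@H]2[C@H]3C(=O)C=C(C)[C@@H]2[C@@]3(C)CC[C@H]1OC(=O)/C(C)=C\C | target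

## Step count and risks
Total step count: 19. Longest linear sequence: 12 steps (steps 1, 2, 5, 6, 11, 12, 13, 14, 15, 17, 18, 19; the branches starting from 4 and from 13 are equally long).

Most likely to fail, first: step 11. A fully substituted enolate must add to a ketone flanked by two bridgeheads and a 1,3-related vinyl group, and the lithium aldolate can revert. The fallback sets out from 20 and comes back at 22. It replaces the basic lithium aldol by a Lewis-acid-driven Mukaiyama addition of an isolated silyl ketene acetal. Dioxanone 20 is deprotonated and O-silylated (LiN(iPr)2, TMSCl, −78 °C) to 2-tert-butyl-5-methyl-4-[(1E)-prop-1-enyl]-6-[(trimethylsilyl)oxy]-4H-1,3-dioxin F1. F1 is added to ketone 12 activated by TiCl4 in CH2Cl2 at −78 °C. The electrophile is now activated instead of the nucleophile, silyl loss makes the addition irreversible, and attack trans to the propenyl group and on the same ketone face should again give 22 after aqueous work-up.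

Second: step 13. The tertiary cyclobutanol is very hindered, and its alkoxide sits next to the C11 silyl ether, so silyl migration or retro-aldol cleavage could compete with xanthate formation. The fallback sets out from 24 and comes back at 27. It avoids any alkoxide: 24 is acylated with oxalyl chloride in CH2Cl2 to the chlorooxoacetate of the tertiary alcohol F2. F2 is coupled with sodium 2-thioxopyridin-1(2H)-olate to the mixed oxalate of N-hydroxypyridine-2-thione F3. Heating F3 in benzene with 2-methylpropane-2-thiol (Barton–Crich radical deoxygenation through double decarboxylation) then gives 27, the cage again allowing hydrogen transfer to C7 only at the position the oxygen left.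

Third: step 6. The thermal ketene cycloaddition has to tolerate a diene and an allylic silyl ether, and its facial selectivity rests on allylic strain alone. The fallback sets out from 9 and comes back at 12. It uses a keteniminium ion instead of a ketene. Acid 9 is converted (1-chloro-N,N,2-trimethylprop-1-en-1-amine, then Me2NH) into (2E,5S,6E)-5-[(tert-butyldimethylsilyl)oxy]-N,N,3,7-tetramethylnona-2,6,8-trienamide F4. F4 is deconjugated (LiN(iPr)2, THF, −78 °C, then kinetic protonation with AcOH) to (5S,6E)-5-[(tert-butyldimethylsilyl)oxy]-N,N,7-trimethyl-3-methylidenenona-6,8-dienamide F5. With Tf2O and 2,4,6-collidine in 1,2-dichloroethane, F5 forms a keteniminium salt that undergoes the same intramolecular [2+2] at lower temperature to the bicyclic cyclobutaniminium triflate F6. Hydrolysis of F6 with aqueous NaHCO3 returns ketone 12.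

Further compounds
F1 | step 11 | 2-tert-butyl-5-methyl-4-[(1E)-prop-1-enyl]-6-[(trimethylsilyl)oxy]-4H-1,3-dioxin (silyl ketene acetal of 20, tert-butyl and propenyl cis) | C[Si](C)(C)OC1=C(C)[C@@H](/C=C/C)O[C@@H](C(C)(C)C)O1
F2 | step 13 | chlorooxoacetate of the tertiary alcohol 24 | ClC(=O)C(=O)O[C@@]1([C@@]3(C)C(=O)O[C@H](C(C)(C)C)O[C@@H]34)[C@H]2[C@@H](O[Si](C)(C)C(C)(C)C)CC(C)[C@@H]1[C@@]2(C)CC4
F3 | step 13 | mixed oxalate of 24 and N-hydroxypyridine-2-thione | S=C5C=CC=CN5OC(=O)C(=O)O[C@@]1([C@@]3(C)C(=O)O[C@H](C(C)(C)C)O[C@@H]34)[C@H]2[C@@H](O[Si](C)(C)C(C)(C)C)CC(C)[C@@H]1[C@@]2(C)CC4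
F4 | step 6 | (2E,5S,6E)-5-[(tert-butyldimethylsilyl)oxy]-N,N,3,7-tetramethylnona-2,6,8-trienamide | CN(C)C(=O)/C=C(\C)C[C@H](O[Si](C)(C)C(C)(C)C)/C=C(\C)C=C
F5 | step 6 | (5S,6E)-5-[(tert-butyldimethylsilyl)oxy]-N,N,7-trimethyl-3-methylidenenona-6,8-dienamide | CN(C)C(=O)CC(=C)C[C@H](O[Si](C)(C)C(C)(C)C)/C=C(\C)C=C
F6 | step 6 | N,N-dimethyl cyclobutaniminium triflate corresponding to ketone 12 | C[N+](C)=C1[C@H]2[C@@H](O[Si](C)(C)C(C)(C)C)CC(=C)[C@@H]1[C@@]2(C)C=C.[O-]S(=O)(=O)C(F)(F)F
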